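**Retrosynthetic overview**

1. The route rests on the bond between C3 of ring C of the genkwanin unit and C6 of ring A of the luteolin unit, which lies next to the 4-hydroxyphenyl group on C2. This aryl is placed first on the future C2 of an open-chain β,β-diaryl enone and moved to the future C3 by an oxidative 1,2-shift, after which ring C is closed (O1–C2).
2. The enone 13 comes from ynone 11 by conjugate hydroarylation with 4-acetoxyphenylboronic acid. The acetate makes this ring the poorer migrating group, and the ring A phenols are masked as methoxymethyl ethers until the acid stage of the key step.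
3. Ynone 11 comes from Sonogashira coupling of 6-iodo-tetra-O-benzylluteolin 4 (three steps from luteolin) with propargylic alcohol 9 (three steps from 5-methoxyresorcinol by directed lithiation and formylation), followed by oxidation.
4. Ring order: the luteolin rings and ring A of the genkwanin unit are bought intact; ring C of the genkwanin unit is the only ring formed (step 10); hydrogenolysis ends the route.

Key step: step 10

Remark: the target SMILES defines no stereo-element, so the crowded C3–C6'' axis is taken as unresolved and all chiral intermediates are carried as racemates.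

**Step 1**
Reactants: 1 luteolin
Product: 2 7,3',4'-tri-O-benzylluteolin
Conditions: BnBr (3.3 equiv), K2CO3, DMF, rt
Reagents that add atoms: benzyl bromide, BrCc1ccccc1
Why: Williamson etherification should alkylate the three free phenols while the 5-hydroxyl, hydrogen-bonded to the C4 carbonyl, stays untouched under mild base.

**Step 2**
Reactants: 2 7,3',4'-tri-O-benzylluteolin
Product: 3 6-iodo-7,3',4'-tri-O-benzylluteolin
Conditions: BnNMe3 ICl2, CaCO3, CH2Cl2/MeOH, rt
Reagents that add atoms: benzyltrimethylammonium dichloroiodate, C[N+](C)(C)Cc1ccccc1.Cl[I-]Cl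
Why: Electrophilic aromatic iodination with this reagent is known to take place ortho to the free phenol of 5-hydroxy-7-alkoxyflavones, so iodine should enter at C6, with CaCO3 taking up the HCl.

**Step 3**
Reactants: 3 6-iodo-7,3',4'-tri-O-benzylluteolin
Product: 4 6-iodo-5,7,3',4'-tetra-O-benzylluteolin
Conditions: BnBr, K2CO3, DMF, 70 °C
Reagents that add atoms: benzyl bromide, BrCc1ccccc1
Why: Williamson etherification under forcing conditions should cap the chelated 5-hydroxyl, which otherwise could cyclise onto the alkyne introduced in step 7.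

**Step 4**
Reactants: 5 5-methoxyresorcinol
Product: 6 1-methoxy-3,5-bis(methoxymethoxy)benzene
Conditions: MOMCl, iPr2NEt, CH2Cl2, 0 °C to rt
Reagents that add atoms: chloromethyl methyl ether, COCCl
Why: O-Alkylation of both phenols gives acetal ethers that direct the lithiation of step 5 and fall off in the acid stage of step 10.

**Step 5**
Reactants: 6 1-methoxy-3,5-bis(methoxymethoxy)benzene
Product: 8 4-methoxy-2,6-bis(methoxymethoxy)benzaldehyde, via aryllithium 7 (not isolated)
Conditions: n-BuLi, TMEDA, THF, 0 °C; then DMF, 0 °C to rt; aq NH4Cl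
Reagents that add atoms: N,N-dimethylformamide, CN(C)C=O; n-butyllithium, [Li]CCCC (its lithium stands only in 7)
Why: Directed ortho-metalation should take place between the two methoxymethoxy groups, where both acetal oxygens coordinate lithium, and the aryllithium is then formylated by DMF.

**Step 6**
Reactants: 8 4-methoxy-2,6-bis(methoxymethoxy)benzaldehyde
Product: 9 rac-1-[4-methoxy-2,6-bis(methoxymethoxy)phenyl]prop-2-yn-1-ol
Conditions: HC≡CMgBr, THF, 0 °C; aq NH4Cl; chromatography on Et3N-washed silica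
Reagents that add atoms: ethynylmagnesium bromide, C#C[Mg]Br
Why: Grignard 1,2-addition to the aldehyde should give the secondary propargylic alcohol as a racemate, whose stereocentre is removed by the oxidation of step 8.

**Step 7**
Reactants: 4 6-iodo-5,7,3',4'-tetra-O-benzylluteolin; 9 rac-1-[4-methoxy-2,6-bis(methoxymethoxy)phenyl]prop-2-yn-1-ol
Product: 10 rac-6-{3-hydroxy-3-[4-methoxy-2,6-bis(methoxymethoxy)phenyl]prop-1-yn-1-yl}-5,7,3',4'-tetra-O-benzylluteolin
Conditions: Pd(PPh3)2Cl2 (cat.), CuI (cat.), Et3N, DMF, 60 °C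
Reagents that add atoms: none
Why: Sonogashira coupling of aryl iodides with terminal alkynes tolerates two flanking alkoxy groups and a free propargylic hydroxyl, so the luteolin C6–alkyne bond should form here.

**Step 8**
Reactants: 10 rac-6-{3-hydroxy-3-[4-methoxy-2,6-bis(methoxymethoxy)phenyl]prop-1-yn-1-yl}-5,7,3',4'-tetra-O-benzylluteolin
Product: 11 6-{3-[4-methoxy-2,6-bis(methoxymethoxy)phenyl]-3-oxoprop-1-yn-1-yl}-5,7,3',4'-tetra-O-benzylluteolin
Conditions: MnO2 (excess), CH2Cl2, rt
Reagents that add atoms: none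
Why: MnO2 oxidation of a benzylic and propargylic alcohol should give the ynone under neutral conditions that spare the acetal and benzyl ethers.

**Step 9**
Reactants: 11 6-{3-[4-methoxy-2,6-bis(methoxymethoxy)phenyl]-3-oxoprop-1-yn-1-yl}-5,7,3',4'-tetra-O-benzylluteolin; 12 4-acetoxyphenylboronic acid
Product: 13 (Z)-3-(4-acetoxyphenyl)-1-[4-methoxy-2,6-bis(methoxymethoxy)phenyl]-3-(5,7,3',4'-tetra-O-benzylluteolin-6-yl)prop-2-en-1-one
Conditions: [Rh(cod)OH]2 (cat.), dioxane/H2O (10:1), 60 °C
Reagents that add atoms: none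
Why: In this rhodium-catalysed conjugate hydroarylation of an ynone the arylrhodium species should add syn across the alkyne with the aryl group on the β carbon and water protonates the rhodium enolate, giving the Z alkene; the geometry is of no consequence for step 10, and neither the flavone nor the β,β-disubstituted product should react further.

**Step 10**
Reactants: 13 (Z)-3-(4-acetoxyphenyl)-1-[4-methoxy-2,6-bis(methoxymethoxy)phenyl]-3-(5,7,3',4'-tetra-O-benzylluteolin-6-yl)prop-2-en-1-one
Product: 15 5-hydroxy-2-(4-hydroxyphenyl)-7-methoxy-3-(5,7,3',4'-tetra-O-benzylluteolin-6-yl)-4H-chromen-4-one, via dimethyl ketal 14 (not isolated)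
Conditions: Tl(NO3)3·3H2O (1.2 equiv), MeOH/CH2Cl2, 0 °C to rt; then HCl, MeOH, 55 °C
Reagents that add atoms: methanol, CO (its two methoxy groups stand in 14 and are lost again on the way to 15)
Why: Proposed new method: trivalent thallium should add to the α carbon of enone 13 while methanol adds to the diaryl carbon, and loss of monovalent thallium then drives a 1,2-shift of the luteolin ring through a bridged phenonium ion (genkwanin C3–luteolin C6 bond), the resulting oxocarbenium ion being trapped by methanol as ketal 14. The closest known reaction type is the Tl(NO3)3-mediated oxidative aryl migration of 2'-oxygenated chalcones to 1,2-diaryl-3,3-dimethoxypropan-1-ones and their acid closure to isoflavones; a substrate whose β carbon carries a second aryl group has not been shown. Warm methanolic HCl should then cleave both methoxymethyl ethers and the acetate and regenerate the oxocarbenium ion, on which either of the two equivalent ring A phenols closes ring C in a 6-exo-trig mode (O1–C2 bond) before loss of methanol gives the chromone. No stereocentre is set, since the one in 14 is erased by that elimination. The step needs the luteolin ring to migrate in preference to the other aryl group: its two ortho benzyloxy groups and para ring oxygen stabilise the phenonium ion, the acetoxy group makes the competing phenyl ring a poor migrating group, and the masked ring A phenols cannot divert the organothallium intermediate to an aurone.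

**Step 11**
Reactants: 15 5-hydroxy-2-(4-hydroxyphenyl)-7-methoxy-3-(5,7,3',4'-tetra-O-benzylluteolin-6-yl)-4H-chromen-4-one
Product: 16 5-hydroxy-2-(4-hydroxyphenyl)-7-methoxy-3-(luteolin-6-yl)-4H-chromen-4-one (CNP0200311.0)
Conditions: H2 (1 atm), Pd/C, THF/MeOH, rt
Reagents that add atoms: none
Why: Catalytic hydrogenolysis should cleave the four benzyl ethers without reducing the chromone double bonds, one of which is tetrasubstituted and the other part of a vinylogous ester.

**Compound list**

1 | luteolin | O=c1cc(-c2ccc(O)c(O)c2)oc2cc(O)cc(O)c12 | starting material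
2 | 7,3',4'-tri-O-benzylluteolin | O=c1cc(-c2ccc(OCc3ccccc3)c(OCc3ccccc3)c2)oc2cc(OCc3ccccc3)cc(O)c12 | intermediate
3 | 6-iodo-7,3',4'-tri-O-benzylluteolin | O=c1cc(-c2ccc(OCc3ccccc3)c(OCc3ccccc3)c2)oc2cc(OCc3ccccc3)c(I)c(O)c12 | intermediate
4 | 6-iodo-5,7,3',4'-tetra-O-benzylluteolin | O=c1cc(-c2ccc(OCc3ccccc3)c(OCc3ccccc3)c2)oc2cc(OCc3ccccc3)c(I)c(OCc3ccccc3)c12 | intermediate
5 | 5-methoxyresorcinol | COc1cc(O)cc(O)c1 | starting material
6 | 1-methoxy-3,5-bis(methoxymethoxy)benzene | COCOc1cc(OC)cc(OCOC)c1 | intermediate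
7 | [4-methoxy-2,6-bis(methoxymethoxy)phenyl]lithium | [Li]c1c(OCOC)cc(OC)cc1OCOC | intermediate
8 | 4-methoxy-2,6-bis(methoxymethoxy)benzaldehyde | COCOc1cc(OC)cc(OCOC)c1C=O | intermediate
9 | rac-1-[4-methoxy-2,6-bis(methoxymethoxy)phenyl]prop-2-yn-1-ol | COCOc1cc(OC)cc(OCOC)c1C(O)C#C | intermediate
10 | rac-6-{3-hydroxy-3-[4-methoxy-2,6-bis(methoxymethoxy)phenyl]prop-1-yn-1-yl}-5,7,3',4'-tetra-O-benzylluteolin | O=c1cc(-c2ccc(OCc3ccccc3)c(OCc3ccccc3)c2)oc2cc(OCc3ccccc3)c(C#CC(O)c3c(OCOC)cc(OC)cc3OCOC)c(OCc3ccccc3)c12 | intermediate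
11 | 6-{3-[4-methoxy-2,6-bis(methoxymethoxy)phenyl]-3-oxoprop-1-yn-1-yl}-5,7,3',4'-tetra-O-benzylluteolin | O=c1cc(-c2ccc(OCc3ccccc3)c(OCc3ccccc3)c2)oc2cc(OCc3ccccc3)c(C#CC(=O)c3c(OCOC)cc(OC)cc3OCOC)c(OCc3ccccc3)c12 | intermediate
12 | 4-acetoxyphenylboronic acid | CC(=O)Oc1ccc(B(O)O)cc1 | starting material
13 | (Z)-3-(4-acetoxyphenyl)-1-[4-methoxy-2,6-bis(methoxymethoxy)phenyl]-3-(5,7,3',4'-tetra-O-benzylluteolin-6-yl)prop-2-en-1-one | COCOc1cc(OC)cc(OCOC)c1C(=O)/C=C(\c1c(OCc2ccccc2)cc2oc(-c3ccc(OCc4ccccc4)c(OCc4ccccc4)c3)cc(=O)c2c1OCc1ccccc1)c1ccc(OC(C)=O)cc1 | intermediate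
14 | rac-3-(4-acetoxyphenyl)-3,3-dimethoxy-1-[4-methoxy-2,6-bis(methoxymethoxy)phenyl]-2-(5,7,3',4'-tetra-O-benzylluteolin-6-yl)propan-1-one | COCOc1cc(OC)cc(OCOC)c1C(=O)C(c1c(OCc2ccccc2)cc2oc(-c3ccc(OCc4ccccc4)c(OCc4ccccc4)c3)cc(=O)c2c1OCc1ccccc1)C(OC)(OC)c1ccc(OC(C)=O)cc1 | intermediate
15 | 5-hydroxy-2-(4-hydroxyphenyl)-7-methoxy-3-(5,7,3',4'-tetra-O-benzylluteolin-6-yl)-4H-chromen-4-one | COc1cc(O)c2c(=O)c(-c3c(OCc4ccccc4)cc4oc(-c5ccc(OCc6ccccc6)c(OCc6ccccc6)c5)cc(=O)c4c3OCc3ccccc3)c(-c3ccc(O)cc3)oc2c1 | intermediate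
16 | 5-hydroxy-2-(4-hydroxyphenyl)-7-methoxy-3-(luteolin-6-yl)-4H-chromen-4-one (CNP0200311.0) | COc1cc(O)c2c(=O)c(-c3c(O)cc4oc(-c5ccc(O)c(O)c5)cc(=O)c4c3O)c(-c3ccc(O)cc3)oc2c1 | target

**Step count and risks**

Total step count: 11. Longest linear sequence: 8 steps (steps 1–3 or 4–6, then 7–11).

Steps most likely to fail:

1. Step 10 (proposed new method). The 4-acetoxyphenyl ring may migrate in place of the luteolin ring, the crowded alkene may resist oxythallation, or trivalent thallium may oxidise the electron-rich rings. The fallback makes the C3–C6'' bond by Suzuki–Miyaura coupling and sets out from iodide 4. Miyaura borylation of 4 (B2pin2, Pd(dppf)Cl2, KOAc, dioxane, 90 °C) should give the pinacol boronate F1. Commercial genkwanin (COc1cc(O)c2c(=O)cc(-c3ccc(O)cc3)oc2c1) is benzylated on both phenols (BnBr, K2CO3, DMF, 80 °C) to 5,4'-di-O-benzylgenkwanin F2. Lithiation of F2 at C3 with LiN(iPr)2 in THF at −78 °C and quenching with I2 should give 3-iodo-5,4'-di-O-benzylgenkwanin F3. Coupling of F1 with F3 (Pd(OAc)2, SPhos, K3PO4, toluene/H2O, 100 °C) should give the hexabenzyl ether F4, and hydrogenolysis under the conditions of step 11 comes back to the route at target 16.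

2. Step 9. Carbometalation at the alkyne carbon shielded by two ortho benzyloxy groups may be slow, so that protodeboronation of 12 outruns the addition. The fallback sets out from ynone 11. Conjugate hydroiodination (NaI, AcOH, rt) should give the (Z)-β-iodo enone F5. Suzuki–Miyaura coupling of F5 with 12 (Pd(PPh3)4, anhydrous K3PO4, dioxane, 70 °C) should give, with retention, F6, the E isomer of 13. F6 is taken through step 10 in place of 13 and comes back to the route at ketal 14.

3. Step 7. Coupling at the di-ortho-substituted iodide may be sluggish, and the electron-rich propargylic alcohol may ionise or isomerise to an enone under warm amine conditions. The fallback sets out from iodide 4 and aldehyde 8 and avoids the alcohol. Sonogashira coupling of 4 with trimethylsilylacetylene (Pd(PPh3)2Cl2, CuI, Et3N, 60 °C) should give the silylalkyne F7, and K2CO3 in MeOH/THF the terminal alkyne F8. Pinnick oxidation of 8 (NaClO2, NaH2PO4, 2-methyl-2-butene, t-BuOH/H2O) should give the acid F9, and 1-chloro-N,N,2-trimethylprop-1-en-1-amine in CH2Cl2 the acid chloride F10 under neutral conditions. Acyl Sonogashira coupling of F8 with F10 (Pd(PPh3)2Cl2, CuI, Et3N, THF, rt) comes back to the route at ynone 11.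

**Further compounds**

F1 | step 10 | 5,7,3',4'-tetra-O-benzylluteolin-6-ylboronic acid pinacol ester | O=c1cc(-c2ccc(OCc3ccccc3)c(OCc3ccccc3)c2)oc2cc(OCc3ccccc3)c(B3OC(C)(C)C(C)(C)O3)c(OCc3ccccc3)c12
F2 | step 10 | 5,4'-di-O-benzylgenkwanin | COc1cc(OCc2ccccc2)c2c(=O)cc(-c3ccc(OCc4ccccc4)cc3)oc2c1
F3 | step 10 | 3-iodo-5,4'-di-O-benzylgenkwanin | COc1cc(OCc2ccccc2)c2c(=O)c(I)c(-c3ccc(OCc4ccccc4)cc3)oc2c1
F4 | step 10 | hexabenzyl ether of the target | COc1cc(OCc2ccccc2)c2c(=O)c(-c3c(OCc4ccccc4)cc4oc(-c5ccc(OCc6ccccc6)c(OCc6ccccc6)c5)cc(=O)c4c3OCc3ccccc3)c(-c3ccc(OCc4ccccc4)cc3)oc2c1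
F5 | step 9 | (Z)-3-iodo-1-[4-methoxy-2,6-bis(methoxymethoxy)phenyl]-3-(5,7,3',4'-tetra-O-benzylluteolin-6-yl)prop-2-en-1-one | COCOc1cc(OC)cc(OCOC)c1C(=O)/C=C(\I)c1c(OCc2ccccc2)cc2oc(-c3ccc(OCc4ccccc4)c(OCc4ccccc4)c3)cc(=O)c2c1OCc1ccccc1
F6 | step 9 | (E)-3-(4-acetoxyphenyl)-1-[4-methoxy-2,6-bis(methoxymethoxy)phenyl]-3-(5,7,3',4'-tetra-O-benzylluteolin-6-yl)prop-2-en-1-one | COCOc1cc(OC)cc(OCOC)c1C(=O)/C=C(\c1ccc(OC(C)=O)cc1)c1c(OCc2ccccc2)cc2oc(-c3ccc(OCc4ccccc4)c(OCc4ccccc4)c3)cc(=O)c2c1OCc1ccccc1
F7 | step 7 | 6-[(trimethylsilyl)ethynyl]-5,7,3',4'-tetra-O-benzylluteolin | O=c1cc(-c2ccc(OCc3ccccc3)c(OCc3ccccc3)c2)oc2cc(OCc3ccccc3)c(C#C[Si](C)(C)C)c(OCc3ccccc3)c12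
F8 | step 7 | 6-ethynyl-5,7,3',4'-tetra-O-benzylluteolin | O=c1cc(-c2ccc(OCc3ccccc3)c(OCc3ccccc3)c2)oc2cc(OCc3ccccc3)c(C#C)c(OCc3ccccc3)c12
F9 | step 7 | 4-methoxy-2,6-bis(methoxymethoxy)benzoic acid | COCOc1cc(OC)cc(OCOC)c1C(=O)O
F10 | step 7 | 4-methoxy-2,6-bis(methoxymethoxy)benzoyl chloride | COCOc1cc(OC)cc(OCOC)c1C(=O)Cl
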